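Of the flask's 1.0 M substrate and 1.30 M reagent, the substrate was the limiting reagent. Each unit of substrate used took one of reagent, so the reagent left equalled the substrate left plus 0.300 M. The flask charged both as the green run did, so I used the green substrate readings for it.

| setting | green | amber | grey | flask |
|---|---|---|---|---|
| substrate | 1 M | 1 M | 1 M | 1.0 M |
| reagent | 1.3 M | 1.3 M | 2.6 M | 1.30 M |
| capture agent | 1.4 M | 2.2 M | 1 M | 1.00 M |
| remark | run made earlier | run made earlier | run made earlier |  |
| time |  |  |  | 2.5 d |

| run | time / h | open intermediate / % | target / % | substrate / % |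
|---|---|---|---|---|
| green | 3.00 | 27.3 | 1.2 | 72.0 |
| green | 5.00 | 35.1 | 2.4 | 58.4 |
| green | 8.00 | 41.5 | 1.7 | 48.0 |
| green | 12.0 | 39.9 | 7.5 | 34.1 |
| green | 20.0 | 35.8 | 12.0 | 22.5 |
| green | 30.0 | 28.5 | 13.8 | 15.6 |
| green | 50.0 | 13.5 | 18.6 | 6.9 |
| amber | 3.00 | 24.6 | 1.6 | 71.9 |
| amber | 5.00 | 31.8 | 0.5 | 59.7 |
| amber | 8.00 | 37.9 | 3.1 | 46.9 |
| amber | 12.0 | 35.7 | 7.5 | 36.1 |
| amber | 20.0 | 28.1 | 9.3 | 20.8 |
| amber | 30.0 | 19.2 | 10.5 | 14.9 |
| amber | 50.0 | 8.4 | 14.3 | 5.7 |
| grey | 3.00 | 45.5 | 2.7 | 50.5 |
| grey | 6.00 | 59.1 | 5.6 | 28.4 |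
| grey | 12.0 | 57.7 | 11.3 | 10.3 |
| grey | 25.0 | 38.0 | 18.5 | 1.9 |
| grey | 50.0 | 14.1 | 24.2 | 0 |

(readings scatter by 1 percentage point)

* time, not beyond 2.5 d, at which the flask holds most open intermediate
* the amount of open intermediate, in percent of the substrate charged, at that time

I compared two times. The making time is how long substrate lasts at the present reagent; the holding time is how long open intermediate lasts. The grey run has the flask's capture agent charge, so I read the holding time there, as amount-hours of open intermediate per amount lost by 25.0 h: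

k = 0.102 /M/h, from the green substrate at 12.0 h

holding time = 19.9 h

making time = 1/(k × reagent left) = 15.2 h at 12.0 h

At the top, making equals loss, so open intermediate over substrate equals the holding ratio, holding time over making time: 1.31. At 12.0 h this gave me 44.6% for the flask.

The forecast gave 44.5% at 0.5 d, since “the intermediate peaks where formation equals decay”.

The flask gave 44.8% at 0.514 d.

    substrate + reagent → open intermediate + by-product (k = 2.74 × 10⁻⁵ /M/s)
    open intermediate → target (k = 6.86 × 10⁻⁶ /s)
    target ⇌ isomer of the product (K = 0.960, k = 3.22 × 10⁻⁵ /s)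
    open intermediate + capture agent → trapped intermediate (k = 7.47 × 10⁻⁶ /M/s)

In the flask at 0.514 d, open intermediate over substrate stood at 1.30. With 0.25 M substrate, the neighbouring flask had 5.20 equiv of reagent, and 80.8% of its charge was left at 2.50 d, so I reckoned it as a pseudo-first-order case. Taking reagent at its charge less half the substrate, the holding ratio became 2.40, and the top, ratio^(1/(1 − ratio)), came to 53.5%. That neighbouring flask gave 52.1%.

The runs were generated by integration for substances that don't exist; the scatter is artificial.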